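The route rests on one disconnection: the bond between C6 of ring A (the aromatic CH between the hydroxyl-bearing C5 and C7 of the phloroglucinol-type ring) and C1'' of the 7-hydroxy-3,7-dimethyloct-2-enyl chain. A soluble aromatic prenyltransferase should forge this bond in a single operation on unprotected natural (2R,3R)-taxifolin at neutral pH, exploiting the high nucleophilicity of C6, so that rings A, B and C and both stereocentres are bought intact and no protecting group is needed. The precursor is the allylic diphosphate of (E)-7-hydroxy-6,7-dihydrogeraniol, prepared in four steps from geranyl acetate by distal-olefin hydration, deacetylation, allylic chlorination and diphosphate displacement.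

Key step: step 5

Remark: diphosphate 8 is drawn as the free acid but is isolated, stored and used as its tris(ammonium) salt; the prenyltransferase NphB is treated as a catalyst obtained by routine heterologous expression and is not counted as a synthetic step.

Step 1
Reactants: 1 geranyl acetate [(2E)-3,7-dimethylocta-2,6-dien-1-yl acetate]
Product: 3 (2E)-7-hydroxy-3,7-dimethyloct-2-en-1-yl acetate, via organomercurial acetate 2 (not isolated)
Conditions: Hg(OAc)2 (1.0 equiv), THF/H2O 1:1, 0 °C to rt; then NaBH4, aq NaOH, 0 °C
Reagents that add atoms: water, O (hydroxyl oxygen of 3); mercury diacetate, CC(=O)O[Hg]OC(C)=O (mercury and one acetate, present in intermediate 2 only)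
Why: Oxymercuration–demercuration should give Markovnikov hydration of the electron-rich distal 6,7-olefin, the 2,3-olefin being slowed by the electron-withdrawing allylic acetate, and NaBH4 then replaces mercury by hydrogen, so that C7 (two methyl groups) and C6 (CH2) are not stereocentres and the E olefin is untouched.

Step 2
Reactants: 3 (2E)-7-hydroxy-3,7-dimethyloct-2-en-1-yl acetate
Product: 4 (2E)-3,7-dimethyloct-2-ene-1,7-diol
Conditions: K2CO3 (0.3 equiv), MeOH, rt
Reagents that add atoms: none
Why: Base-catalysed transesterification (Zemplén-type methanolysis) should remove the primary allylic acetate without touching the trisubstituted E olefin or the tertiary alcohol.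

Step 3
Reactants: 4 (2E)-3,7-dimethyloct-2-ene-1,7-diol
Product: 6 (6E)-8-chloro-2,6-dimethyloct-6-en-2-ol, via alkoxydimethylsulfonium chloride 5 (not isolated)
Conditions: NCS (1.2 equiv), Me2S (1.4 equiv), CH2Cl2, −40 °C to 0 °C
Reagents that add atoms: N-chlorosuccinimide, O=C1CCC(=O)N1Cl (chlorine of 6); dimethyl sulfide, CSC (sulfonium group of intermediate 5 only)
Why: In this Corey–Kim chlorination the sulfonium salt formed from NCS and Me2S should activate the unhindered primary allylic hydroxyl as alkoxysulfonium salt 5, which chloride opens by SN2 at C1 without allylic transposition or loss of E geometry, whereas the tertiary hydroxyl cannot be displaced in this way and is recovered on work-up.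

Step 4
Reactants: 6 (6E)-8-chloro-2,6-dimethyloct-6-en-2-ol; 7 tris(tetrabutylammonium) hydrogen diphosphate (2 equiv)
Product: 8 (2E)-7-hydroxy-3,7-dimethyloct-2-en-1-yl diphosphate (isolated as the tris(ammonium) salt)
Conditions: dry MeCN, rt; then sulfonic acid cation-exchange resin (ammonium form), 25 mM NH4HCO3 in 2% iPrOH/H2O; cellulose chromatography (iPrOH/MeCN/0.1 M aq NH4HCO3); lyophilisation
Reagents that add atoms: none
Why: SN2 displacement of the primary allylic chloride by the organic-soluble diphosphate anion in a dry dipolar aprotic solvent (the standard halide-to-diphosphate preparation of prenyl diphosphates) should occur at C1 with the E olefin retained, the excess of salt suppressing double alkylation and the tertiary alcohol remaining a spectator.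

Step 5
Reactants: 8 (2E)-7-hydroxy-3,7-dimethyloct-2-en-1-yl diphosphate (tris(ammonium) salt, 1.5 equiv); 9 (+)-(2R,3R)-taxifolin
Product: 10 (2R,3R)-2-(3,4-dihydroxyphenyl)-3,5,7-trihydroxy-6-[(2E)-7-hydroxy-3,7-dimethyloct-2-en-1-yl]-2,3-dihydro-4H-chromen-4-one (target)
Conditions: recombinant His-tagged aromatic prenyltransferase NphB (soluble ABBA-fold enzyme of Streptomyces), MgCl2 (5 mM), sodium ascorbate (1 mM), 50 mM Tris-HCl pH 7.5, DMSO (5 vol%), 30 °C, argon, dark; EtOAc extraction; C18 HPLC (MeCN/H2O, 0.1% HCO2H)
Reagents that add atoms: none
Why: Proposed new method: inside the enzyme barrel the magnesium ion and basic residues bind the diphosphate of 8 and ionise the C1''–O bond to a tight allyl cation/diphosphate ion pair, the electron-rich C6 of ring A of 9 attacks C1'' in an electrophilic aromatic substitution (enzymatic Friedel–Crafts alkylation), and loss of the C6 proton restores the arene. The closest known reaction type is geranyl transfer from geranyl diphosphate to C6 of 5,7-dihydroxyflavanones such as naringenin by NphB and related soluble prenyltransferases, together with their tolerance of non-natural allylic diphosphates; here the acceptor differs only by the 3-OH and the donor only by water added across the remote C6''–C7'' olefin, which leaves the reacting C1''–C3'' allyl unit unchanged. No ring is closed and no stereocentre is created: C2 and C3 keep the 2R,3R configuration because the medium is neutral, and the E olefin is retained because bonding occurs at C1'' without allylic transposition. The step needs selectivity for C6 over C8, O7 and ring B and for C1'' over C3''; this should be secured by the way the pocket holds ring A over the diphosphate-bound C1'' and by the intrinsic nucleophilicity of C6, the only ring carbon lying between two carbons that bear free hydroxyl groups, with any 7-O-ether removed by HPLC. Ascorbate and argon protect the catechol of ring B, the neutral buffer avoids acid-induced chroman formation between the chain and the 5-OH or 7-OH, and if turnover is slow the residues lining the chain-terminus pocket are the place for homologue screening or mutation.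

Compound list
1 | geranyl acetate, (2E)-3,7-dimethylocta-2,6-dien-1-yl acetate | C/C(=C\COC(C)=O)CCC=C(C)C | starting material
2 | (2E)-6-(acetoxymercurio)-7-hydroxy-3,7-dimethyloct-2-en-1-yl acetate (racemic at C6) | C/C(=C\COC(C)=O)CCC([Hg]OC(C)=O)C(C)(C)O | intermediate
3 | (2E)-7-hydroxy-3,7-dimethyloct-2-en-1-yl acetate | C/C(=C\COC(C)=O)CCCC(C)(C)O | intermediate
4 | (2E)-3,7-dimethyloct-2-ene-1,7-diol | C/C(=C\CO)CCCC(C)(C)O | intermediate
5 | {[(2E)-7-hydroxy-3,7-dimethyloct-2-en-1-yl]oxy}dimethylsulfonium chloride | C/C(=C\CO[S+](C)C)CCCC(C)(C)O.[Cl-] | intermediate
6 | (6E)-8-chloro-2,6-dimethyloct-6-en-2-ol | C/C(=C\CCl)CCCC(C)(C)O | intermediate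
7 | tris(tetrabutylammonium) hydrogen diphosphate | CCCC[N+](CCCC)(CCCC)CCCC.CCCC[N+](CCCC)(CCCC)CCCC.CCCC[N+](CCCC)(CCCC)CCCC.OP(=O)([O-])OP(=O)([O-])[O-] | starting material
8 | (2E)-7-hydroxy-3,7-dimethyloct-2-en-1-yl diphosphate (drawn as the free acid, used as the tris(ammonium) salt) | C/C(=C\COP(=O)(O)OP(=O)(O)O)CCCC(C)(C)O | intermediate
9 | (+)-(2R,3R)-taxifolin, (2R,3R)-2-(3,4-dihydroxyphenyl)-3,5,7-trihydroxy-2,3-dihydro-4H-chromen-4-one | Oc1cc2c(c(O)c1)C(=O)[C@H](O)[C@@H](c1ccc(O)c(O)c1)O2 | starting material
10 | (2R,3R)-2-(3,4-dihydroxyphenyl)-3,5,7-trihydroxy-6-[(2E)-7-hydroxy-3,7-dimethyloct-2-en-1-yl]-2,3-dihydro-4H-chromen-4-one | C/C(=C\Cc1c(O)cc2c(c1O)C(=O)[C@H](O)[C@@H](c1ccc(O)c(O)c1)O2)CCCC(C)(C)O | target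

Total step count: 5. Longest linear sequence: 5 steps (1 to 3 to 4 to 6 to 8 to 10); taxifolin 9 and diphosphate salt 7 are bought.

Steps most likely to fail

Step 5 (proposed new method). The polar chain terminus of the donor or the 3-OH of the acceptor may prevent productive binding, so that transfer is slow, the donor is merely hydrolysed, or the chain is delivered to O7 or C8. The fallback uses known chemistry, sets out from allylic chloride 6 and taxifolin 9, and comes back to the route at 10. Taxifolin is converted into its 7-phenolate with DBU (1.0 equiv) in degassed THF at 0 °C under argon and treated with 6, warming to rt. This is the classical direct nuclear C-alkylation of the ambident phenolate of 5,7-dihydroxyflavanones and acylphloroglucinols with allylic halides. The C6 product should be accompanied by C8 and O7 isomers, from which it would be separated by C18 HPLC and assigned by HMBC from the chelated 5-OH. One equivalent of base at low temperature should limit enolisation at C3 and opening of ring C, and the tertiary alcohol and E olefin are inert to base. No compound beyond those of the route is made (F0).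

Step 4. The allylic diphosphate may ionise or hydrolyse during cation exchange and cellulose chromatography, and the diphosphate may be alkylated twice, so that little pure donor is recovered. The fallback sets out from diol 4 and comes back at 8, bypassing chloride 6 and therefore step 3 as well. Diol 4 is phosphorylated directly with trichloroacetonitrile and bis(triethylammonium) hydrogen phosphate in MeCN at rt, the known one-pot activation that is used to turn allylic terpene alcohols into their phosphates. The primary allylic hydroxyl is esterified first to (2E)-7-hydroxy-3,7-dimethyloct-2-en-1-yl dihydrogen phosphate F1, which is phosphorylated again in the same pot. Diphosphate 8 is separated from mono- and triphosphate on silica with iPrOH/conc. aq NH3/H2O and obtained as its ammonium salt. The hindered tertiary hydroxyl should not be phosphorylated.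

Step 1. The two olefins may not be discriminated cleanly, the mercurinium ion may trigger cation–olefin cyclisation, the acetate may be partly lost in the alkaline demercuration, and traces of mercury could be carried towards the enzyme. The fallback sets out from geranyl acetate 1 and comes back at diol 4, making step 2 unnecessary. Known selective epoxidation of the more electron-rich distal olefin with mCPBA (1.0 equiv, CH2Cl2, NaHCO3, 0 °C) gives (2E)-6,7-epoxy-3,7-dimethyloct-2-en-1-yl acetate F2. LiAlH4 in THF (0 °C to rt) then delivers hydride to the less substituted epoxide carbon C6, giving the tertiary alcohol, and cleaves the acetate in the same operation to give 4.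

Further compounds
F0 | step 5 | none | none
F1 | step 4 | (2E)-7-hydroxy-3,7-dimethyloct-2-en-1-yl dihydrogen phosphate | C/C(=C\COP(=O)(O)O)CCCC(C)(C)O
F2 | step 1 | (2E)-6,7-epoxy-3,7-dimethyloct-2-en-1-yl acetate (racemic) | C/C(=C\COC(C)=O)CCC1OC1(C)C
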